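(The data are simulated with constants of no real substance, and the scatter is random.)

Slowness is what east buys: substrate enters over 40 h, while zeta had substrate down to 4% by 0.417 d, a time shorter than that feed. The early portions of substrate in east should therefore meet standing partner, as in zeta; the later ones need not, since the reckoning below has the partner charge paying for part of the substrate.

| setting | gamma | eta | zeta | north-west | west | east |
|---|---|---|---|---|---|---|
| substrate | 0.30 M | 0.30 M | 0.30 M | 0.30 M | 0.30 M | 0.30 M (fed, over 40 h) |
| partner | 0.33 M | 0.17 M | 0.66 M | 0.330 M | 0.330 M (fed, over 40 h) | 0.330 M |
| remark | run made earlier | run made earlier | run made earlier | everything together at the start | all else is in the flask from the start; the feed brings no volume worth counting | all else is in the flask from the start; the feed brings no volume worth counting |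
| time |  |  |  | 2.5 d | 2.5 d | 2.5 d |

| run | time / d | triple product / % | substrate / % |
|---|---|---|---|
| gamma | 0.208 | 11 | 31 |
| gamma | 0.333 | 9 | 28 |
| gamma | 0.500 | 11 | 22 |
| gamma | 0.625 | 9 | 15 |
| gamma | 1.04 | 9 | 15 |
| gamma | 1.67 | 9 | 14 |
| gamma | 2.50 | 5 | 12 |
| eta | 0.250 | 4 | 55 |
| eta | 0.333 | 0 | 48 |
| eta | 0.500 | 0 | 50 |
| eta | 0.833 | 4 | 47 |
| eta | 1.25 | 2 | 50 |
| eta | 2.08 | 1 | 46 |
| eta | 3.00 | 0 | 49 |
| zeta | 0.417 | 46 | 4 |
| zeta | 0.833 | 51 | 1 |
| zeta | 1.25 | 47 | 0 |
| zeta | 1.67 | 46 | 3 |
| zeta | 2.00 | 50 | 3 |
| zeta | 2.50 | 51 | 0 |
| zeta | 3.00 | 47 | 0 |

(scatter of a reading: 2 percentage points)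

- a species is counted by the substrate in it: one side product counts as two
- what was read earlier has a scatter of 2 percentage points, one standard deviation
- steps that have been proposed: partner + first product -> bis adduct; substrate + bis adduct -> side product; substrate + partner -> first product; partner + bis adduct -> triple product; triple product <-> isomer of the product

- the best flask by amount of triple product, in percent of the substrate charged; "all alike" if 1.5 percentage points covers them all (north-west / west / east / all alike)
- amount of triple product at the end, in percent of the substrate charged, north-west
- amount of triple product at the end, in percent of the substrate charged, west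
- amount of triple product at the end, in percent of the substrate charged, east

For the bench, reckon east by one quantity: the partner price, the partner spent per substrate consumed. Substrate ending in side product costs one partner, and substrate ending in triple product costs 3. Zeta gives the share y of consumed substrate that is triple product, with the rest read as side product:

y = 48.3%

price = 1 + 2y = 1.97

East charges 1.10 partner per substrate, so:

substrate consumed = 56.0%

triple product = y × consumed = 27.0%

The charge buys less than the whole substrate, which makes partner the limiting reagent. At 2.5 d, east should hold about 44.0% substrate unconsumed. Leave the feed at its pace: gamma, with these charges together at the start, read 5% to 11% triple product, less than 27.0%. North-west repeats gamma, and west is reckoned lower still, without a firm figure.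

The forecast gave east, with 9% north-west, 4% west and 28% east: “East keeps substrate low, so each substrate takes three partners”.

East holds 24.5% triple product, and east leads north-west by 15 percentage points; west holds 6.02%.

    partner + first product → bis adduct (k = 8.20 M⁻¹ h⁻¹)
    substrate + bis adduct → side product (k = 1.30 M⁻¹ h⁻¹)
    substrate + partner → first product (k = 2.20 M⁻¹ h⁻¹)
    partner + bis adduct → triple product (k = 2.30 M⁻¹ h⁻¹)
    triple product ⇌ isomer of the product (K = 0.140, k = 0.0410 h⁻¹)

East ends with 45.9% substrate beside 0% partner. It paid 2.03, close to the 1.97 from zeta. Isomer of the product also costs 3, so this price counts it with triple product: 28.0% reckoned, 27.9% standing. North-west, with 12.8% substrate and 0% partner, paid 1.26, which reckons 11.4% against 11.1% standing.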